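**Assumption:** the target has no stereogenic element (it is achiral), so there is no enantiomer to select. The one stereocentre made on the way (carbinol 3, racemic) is erased in step 2.

## Retrosynthetic overview

1. Target 14 ⇐ tetramethyl ether 13 by global O-demethylation (last step).
2. 13 ⇐ salicylaldehyde 7 + aroyl sulfoxonium ylide 11: a Rh(III)-catalysed aldehydic C–H activation / carbene insertion / cyclodehydration builds the pyranone (ring C). This is the only ring formed; rings A and B are bought.
3. 7 ⇐ phenol 5 by chelation-controlled ortho-formylation. The single free OH sits next to the benzyl group, so O1 and C8 are locked and no 6-/8-benzyl ambiguity can arise.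
4. 5 ⇐ commercial aldehyde 1 + aryl Grignard 2, then ionic deoxygenation: the first CHO becomes the benzylic CH2, and a new CHO is later placed on the other ortho carbon.
5. Avoided on purpose: chalcone or Baker–Venkataraman assembly from a C-benzylated phloroacetophenone, and direct benzylation of apigenin.

## Route

**Step 1**
Reactants: 1 2-hydroxy-4,6-dimethoxybenzaldehyde; 2 4-methoxyphenylmagnesium bromide
Product: 3 2-[hydroxy(4-methoxyphenyl)methyl]-3,5-dimethoxyphenol (racemic)
Conditions: 2 (3.0 equiv, 0.5 M in THF), THF, 0 → 45 °C, 3 h; sat. aq NH4Cl; crude used at once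
Reagents that add atoms: none
Why: Grignard 1,2-addition to the aldehyde after the first equivalent has deprotonated the phenol (the 6-OMe/phenoxide chelate Mg and guide the second equivalent); the new carbinol centre is racemic and is removed in step 2.

**Step 2**
Reactants: 3 2-[hydroxy(4-methoxyphenyl)methyl]-3,5-dimethoxyphenol
Product: 5 3,5-dimethoxy-2-(4-methoxybenzyl)phenol, via o-quinone methide 4 (not isolated)
Conditions: Et3SiH (4 equiv), TFA (5 equiv, added last), CH2Cl2 (0.02 M), −20 → 0 °C, 30 min
Reagents that add atoms: none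
Why: Ionic hydrogenation, in which acid ionises the doubly activated benzhydrol to the o-quinone methide (as its O-protonated cation) and the silane delivers hydride to the benzylic carbon; no stereocentre remains.

**Step 3**
Reactants: 5 3,5-dimethoxy-2-(4-methoxybenzyl)phenol
Product: 7 2-hydroxy-4,6-dimethoxy-3-(4-methoxybenzyl)benzaldehyde, via salicyl alcohol 6 (not isolated)
Conditions: MgCl2 (anhydrous, 2 equiv), Et3N (4 equiv), (CH2O)n (7 equiv), MeCN, reflux, 4 h; 1 M HCl work-up
Reagents that add atoms: paraformaldehyde (as formaldehyde), C=O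
Why: Casiraghi–Skattebøl ortho-formylation, in which the magnesium phenoxide delivers formaldehyde only to the one free ortho carbon and a second formaldehyde oxidises the Mg-bound salicyl alcohol by hydride transfer, so the para position is untouched.

**Step 4**
Reactants: 8 trimethylsulfoxonium iodide; 9 4-methoxybenzoyl chloride
Product: 11 2-(dimethyl(oxo)-λ6-sulfanylidene)-1-(4-methoxyphenyl)ethan-1-one, via dimethylsulfoxonium methylide 10 (not isolated)
Conditions: 8 (3 equiv), KOtBu (3 equiv), THF, reflux, 2 h; then 9 (1 equiv), 0 °C → rt, 1 h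
Reagents that add atoms: none
Why: C-acylation of the Corey–Chaykovsky ylide by the acid chloride, with a second equivalent of the methylide deprotonating the acylated sulfoxonium salt to give the stable, crystalline keto-ylide.

**Step 5 (key step)**
Reactants: 7 2-hydroxy-4,6-dimethoxy-3-(4-methoxybenzyl)benzaldehyde; 11 2-(dimethyl(oxo)-λ6-sulfanylidene)-1-(4-methoxyphenyl)ethan-1-one
Product: 13 5,7-dimethoxy-8-(4-methoxybenzyl)-2-(4-methoxyphenyl)-4H-chromen-4-one, via hydroxyaryl diketone 12 (not isolated)
Conditions: 11 (1.5 equiv), [Cp*RhCl2]2 (4 mol %), AgSbF6 (16 mol %), PivOH (1 equiv), DCE, 100 °C, 12 h; then TsOH·H2O (20 mol %), 80 °C, 1 h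
Reagents that add atoms: none
Why: Rh(III)-catalysed OH-directed aldehydic C–H activation gives a five-membered acyl rhodacycle, the sulfoxonium ylide serves as carbene precursor (loss of DMSO), migratory insertion and protodemetalation give the 1,3-diketone, and acid cyclodehydration through the only free phenol closes the pyranone (C–H activation/annulation of salicylaldehydes with sulfoxonium ylides), placing the benzyl group at C8 without ambiguity.

**Step 6**
Reactants: 13 5,7-dimethoxy-8-(4-methoxybenzyl)-2-(4-methoxyphenyl)-4H-chromen-4-one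
Product: 14 5,7-dihydroxy-8-(4-hydroxybenzyl)-2-(4-hydroxyphenyl)-4H-chromen-4-one (target)
Conditions: BBr3 (12 equiv, 1 M in CH2Cl2), CH2Cl2, −78 → 40 °C, 16 h; then ice/H2O
Reagents that add atoms: none
Why: Lewis-acid aryl methyl ether cleavage (O–B coordination, then bromide SN2 at methyl, the 5-OMe assisted by C4=O chelation) removes all four methyl groups under anhydrous conditions that do not open the pyranone, so the 8-benzyl group cannot migrate to C6 (no Wessely–Moser isomerisation).

## Compound list

1 | 2-hydroxy-4,6-dimethoxybenzaldehyde | COc1cc(O)c(C=O)c(OC)c1 | starting material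
2 | 4-methoxyphenylmagnesium bromide | COc1ccc([Mg]Br)cc1 | starting material
3 | 2-[hydroxy(4-methoxyphenyl)methyl]-3,5-dimethoxyphenol (racemic) | COc1ccc(cc1)C(O)c1c(O)cc(OC)cc1OC | intermediate
4 | 3,5-dimethoxy-6-[(4-methoxyphenyl)methylidene]cyclohexa-2,4-dien-1-one (o-quinone methide, transient, alkene geometry undefined, not isolated) | COc1ccc(C=C2C(=O)C=C(OC)C=C2OC)cc1 | intermediate
5 | 3,5-dimethoxy-2-(4-methoxybenzyl)phenol | COc1ccc(Cc2c(O)cc(OC)cc2OC)cc1 | intermediate
6 | 2-(hydroxymethyl)-3,5-dimethoxy-6-(4-methoxybenzyl)phenol (salicyl alcohol, Mg-bound, not isolated) | COc1ccc(Cc2c(O)c(CO)c(OC)cc2OC)cc1 | intermediate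
7 | 2-hydroxy-4,6-dimethoxy-3-(4-methoxybenzyl)benzaldehyde | COc1ccc(Cc2c(O)c(C=O)c(OC)cc2OC)cc1 | intermediate
8 | trimethylsulfoxonium iodide | C[S+](C)(C)=O.[I-] | starting material
9 | 4-methoxybenzoyl chloride | COc1ccc(cc1)C(=O)Cl | starting material
10 | dimethylsulfoxonium methylide (not isolated) | [CH2-][S+](C)(C)=O | intermediate
11 | 2-(dimethyl(oxo)-λ6-sulfanylidene)-1-(4-methoxyphenyl)ethan-1-one | COc1ccc(cc1)C(=O)C=S(C)(C)=O | intermediate
12 | 1-[2-hydroxy-4,6-dimethoxy-3-(4-methoxybenzyl)phenyl]-3-(4-methoxyphenyl)propane-1,3-dione (not isolated) | COc1ccc(Cc2c(O)c(C(=O)CC(=O)c3ccc(OC)cc3)c(OC)cc2OC)cc1 | intermediate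
13 | 5,7-dimethoxy-8-(4-methoxybenzyl)-2-(4-methoxyphenyl)-4H-chromen-4-one | COc1ccc(Cc2c(OC)cc(OC)c3c(=O)cc(-c4ccc(OC)cc4)oc23)cc1 | intermediate
14 | 5,7-dihydroxy-8-(4-hydroxybenzyl)-2-(4-hydroxyphenyl)-4H-chromen-4-one | O=c1cc(-c2ccc(O)cc2)oc2c(Cc3ccc(O)cc3)c(O)cc(O)c12 | target

## Step count and risks

Total step count: 6. Longest linear sequence: 5 (steps 1, 2, 3, 5, 6); step 4 is a one-step branch.

The three steps most likely to fail:

**Step 5 (Rh annulation).** The aldehyde is very electron-rich and flanked by OH and OMe, so C–H activation may be slow, and the ylide may instead add as a nucleophile to the aldehyde. The fallback sets out from 7 and comes back at 13, replacing C–H activation by an ynone cyclisation. 4-Ethynylanisole is deprotonated with n-BuLi (THF, −78 °C) to lithium (4-methoxyphenyl)acetylide F2, and 2.5 equiv of it are added to 7. This gives the propargylic alcohol 1-[2-hydroxy-4,6-dimethoxy-3-(4-methoxybenzyl)phenyl]-3-(4-methoxyphenyl)prop-2-yn-1-ol F3. MnO2 in CH2Cl2 oxidises it to the ynone 1-[2-hydroxy-4,6-dimethoxy-3-(4-methoxybenzyl)phenyl]-3-(4-methoxyphenyl)prop-2-yn-1-one F4. Et2NH in refluxing EtOH then effects the 6-endo closure through the β-enaminone (this avoids the 5-exo aurone) and delivers 13.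

**Step 6 (global demethylation).** The 7-OMe of flavones is slow to cleave, and forcing conditions risk partial products or acid-induced change at the benzylated ring. The fallback sets out from 13 and comes back at 14 in two stages with different mechanisms. BCl3 (CH2Cl2, −20 → 0 °C) removes only the carbonyl-chelated 5-OMe to give 5-hydroxy-7-methoxy-8-(4-methoxybenzyl)-2-(4-methoxyphenyl)-4H-chromen-4-one F5. The remaining three ethers are then cleaved by chloride SN2 in an anhydrous pyridine hydrochloride melt (190 °C, 2 h) to give 14. The 8- versus 6-benzyl position is checked by HMBC afterwards.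

**Step 2 (ionic deoxygenation).** The cation from 3 is so stabilised that hydride transfer may be slow, and Friedel–Crafts oligomerisation with the phloroglucinol-type ring can compete. The fallback sets out from 1 and comes back at 5, generating the same o-quinone methide 4 under basic conditions. 1 is acylated (Boc2O, i-Pr2NEt, cat. DMAP, CH2Cl2) to tert-butyl (2-formyl-3,5-dimethoxyphenyl) carbonate F1. Addition of 2 (1.05 equiv, THF, −78 °C) gives the magnesium alkoxide. On warming, the Boc group migrates to the benzylic oxygen and tert-butyl carbonate is expelled, forming 4. LiBH4, added before warming, reduces 4 in the same flask by 1,4-hydride addition to give 5.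

## Further compounds

F1 | step 2 | tert-butyl (2-formyl-3,5-dimethoxyphenyl) carbonate | COc1cc(OC)c(C=O)c(OC(=O)OC(C)(C)C)c1
F2 | step 5 | lithium (4-methoxyphenyl)acetylide | [Li]C#Cc1ccc(OC)cc1
F3 | step 5 | 1-[2-hydroxy-4,6-dimethoxy-3-(4-methoxybenzyl)phenyl]-3-(4-methoxyphenyl)prop-2-yn-1-ol (racemic) | COc1ccc(Cc2c(O)c(C(O)C#Cc3ccc(OC)cc3)c(OC)cc2OC)cc1
F4 | step 5 | 1-[2-hydroxy-4,6-dimethoxy-3-(4-methoxybenzyl)phenyl]-3-(4-methoxyphenyl)prop-2-yn-1-one | COc1ccc(Cc2c(O)c(C(=O)C#Cc3ccc(OC)cc3)c(OC)cc2OC)cc1
F5 | step 6 | 5-hydroxy-7-methoxy-8-(4-methoxybenzyl)-2-(4-methoxyphenyl)-4H-chromen-4-one | COc1ccc(Cc2c(OC)cc(O)c3c(=O)cc(-c4ccc(OC)cc4)oc23)cc1
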